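**Plan**

- Retrosynthesis: the two cinnamoyl esters are cut last, back to (−)-quinide 14, whose 1,5-lactone protects C5–OH and the carboxyl. The cis-3,4-diol is cut to the alkene 13. The carbocycle is then cut at C1–C6 and C4–C5 into a 2-pyrone and methyl vinyl ketone. (Quinic acid numbering: C1 carries OH and CO2H, C3–OH is cis to C4–OH, C5–OH is cis to the carboxyl.)
- Enabling feature: C1 (tertiary OH plus CO2H) and the oxygen-bearing C4 are 1,4-related in the ring. They match C6 (ring O plus ester) and C3 (OH plus lactone C=O) of methyl 3-hydroxy-2-oxo-2H-pyran-6-carboxylate, made from mucic acid. The pyrone ring oxygen becomes the C1–OH, the 6-ester becomes the C1 carboxyl, and the pyrone C2 lactone bridge is a temporary ring, later lost as CO2.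
- Forward order: pyrone (steps 1–2); dearomatising [4+2] builds the carbocycle as a 2-oxabicyclo[2.2.2]octenone (step 3); Baeyer–Villiger puts oxygen on C5; the bridge is switched to the quinide-type lactone; the C4 carbon is excised; the alkene is moved from C2=C3 to C3=C4 and dihydroxylated; two acylations; acid hydrolysis.
- Stereochemistry: C1 (absolute) from the catalyst-controlled cycloaddition; C5 from endo addition, kept by the retentive Baeyer–Villiger; C3 and C4 from convex-face OsO4 addition to the bicyclic ene-lactone; the E-alkenes are bought.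

Key step: step 3

Assumption: the route is written for the thiourea pseudoenantiomer (quinidine- or quinine-derived) that gives the (1R,4S,5R) adduct 5, and 3,4-diacetoxycinnamic acid and 4-acetoxycinnamic acid are taken as catalogue compounds.

**Route**

Step 1
Reactants: 1 mucic acid (galactaric acid)
Product: 2 3-acetoxy-2-oxo-2H-pyran-6-carboxylic acid
Conditions: Ac2O, pyridine, 100 °C; then 2 M HCl (work-up)
Reagents that add atoms: acetic anhydride CC(=O)OC(C)=O
Why: Peracetylation, two β-eliminations of acetic acid and δ-lactonisation should convert the aldaric acid into the 3-acetoxy-2-pyrone (dehydrative cyclisation of aldaric acids), with all four stereocentres of the meso acid deliberately removed.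

Step 2
Reactants: 2 3-acetoxy-2-oxo-2H-pyran-6-carboxylic acid
Product: 3 methyl 3-hydroxy-2-oxo-2H-pyran-6-carboxylate
Conditions: MeOH, H2SO4 (cat.), reflux
Reagents that add atoms: methanol CO
Why: Fischer esterification of the acid and acid-catalysed methanolysis of the enol acetate should occur in one pot and free the acidic 3-OH needed for the cycloaddition.

Step 3
Reactants: 3 methyl 3-hydroxy-2-oxo-2H-pyran-6-carboxylate; 4 methyl vinyl ketone (but-3-en-2-one)
Product: 5 methyl (1R,4S,5R)-5-acetyl-4-hydroxy-3-oxo-2-oxabicyclo[2.2.2]oct-7-ene-1-carboxylate (acetyl endo, i.e. syn to C7=C8 and anti to the lactone bridge)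
Conditions: 1-[3,5-bis(trifluoromethyl)phenyl]-3-[(6-methoxyquinolin-4-yl)(5-vinylquinuclidin-2-yl)methyl]thiourea (10 mol %; the 9-epi-quinidine or 9-epi-quinine pseudoenantiomer, whichever delivers 5), 4 (5 equiv), Et2O, −20 → 0 °C
Reagents that add atoms: none
Why: The quinuclidine nitrogen deprotonates the 3-OH to an ion-paired pyronate while the thiourea hydrogen-bonds the enone, and an asynchronous [4+2] addition follows in which pyrone C6 (the vinylogous carbon terminus of the 3-oxido dienolate) bonds to the β-CH2 of 4 and the enolate carbon bonds to C3, dearomatising the pyrone. The closest known reaction type is the base- or cinchona-catalysed Diels–Alder reaction of 3-hydroxy-2-pyrones with enones, acrylates and acrylonitriles. The cyclohexene ring closes by suprafacial [4+2] addition across C6 and C3 of the pyrone (if stepwise, Michael addition then 6-exo-trig aldol onto the C3 ketone), the lactone bridge being already present. C1 and C4 are set together, their relative configuration fixed by the bridge and their absolute sense by the catalyst shielding one face of the pyronate, and C5 is set by the endo position of the hydrogen-bonded acetyl group under the diene. The step needs regio-, endo- and facial selectivity, and the polarity of the substrate (nucleophilic C6, electrophilic C3 once C6 has bonded) secures the regiochemistry: CH2 next to the quaternary ester-bearing carbon and the acetyl carbon next to the carbinol carbon. The 6-ester makes the pyronate less nucleophilic than the parent, hence excess enone.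

Step 4
Reactants: 5 methyl (1R,4S,5R)-5-acetyl-4-hydroxy-3-oxo-2-oxabicyclo[2.2.2]oct-7-ene-1-carboxylate
Product: 6 methyl (1R,4S,5R)-5-acetoxy-4-hydroxy-3-oxo-2-oxabicyclo[2.2.2]oct-7-ene-1-carboxylate
Conditions: Me3SiOOSiMe3 (3 equiv), SnCl4 (0.3 equiv), 4 Å MS, CH2Cl2, −20 → 25 °C; aq. citric acid work-up
Reagents that add atoms: bis(trimethylsilyl) peroxide C[Si](C)(C)OO[Si](C)(C)C
Why: Baeyer–Villiger oxidation in which the secondary ring carbon migrates in preference to methyl with retention, so the endo C5 configuration passes into the acetate; the silyl peroxide/Lewis acid system is chosen because it does not epoxidise the C7=C8 alkene, and in-flask silylation of the tertiary OH should block retro-aldol opening until work-up.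

Step 5
Reactants: 6 methyl (1R,4S,5R)-5-acetoxy-4-hydroxy-3-oxo-2-oxabicyclo[2.2.2]oct-7-ene-1-carboxylate
Product: 8 (1R,4S,5R)-1,4-dihydroxy-7-oxo-6-oxabicyclo[3.2.1]oct-2-ene-4-carboxylic acid, via triol diacid 7 (not isolated)
Conditions: LiOH, THF/H2O, 0 → 25 °C; 1 M HCl to pH 1, evaporate; then TsOH·H2O (cat.), toluene/DMF, 90 °C
Reagents that add atoms: lithium hydroxide [Li+].[OH-]
Why: Saponification opens the strained bridged δ-lactone and cleaves the acetate and methyl ester, and on acidic heating the C1 carboxyl, now cis-1,3 to the C5 hydroxyl, should close the five-membered quinide-type lactone (as quinic acid gives quinide), which masks C5–OH and the C1 carboxyl and leaves only the C4 carboxyl free without touching a stereocentre.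

Step 6
Reactants: 8 (1R,4S,5R)-1,4-dihydroxy-7-oxo-6-oxabicyclo[3.2.1]oct-2-ene-4-carboxylic acid
Product: 9 (1R,5R)-1-hydroxy-6-oxabicyclo[3.2.1]oct-2-ene-4,7-dione
Conditions: Pb(OAc)4 (1.1 equiv), MeCN/AcOH, 0 → 25 °C
Reagents that add atoms: none
Why: Oxidative decarboxylation of the α-hydroxy acid by lead tetraacetate removes the former pyrone C2 carbon as CO2 and leaves the C4 ketone conjugated with C2=C3; the α-hydroxy lactone at C1 is an ester and is not cleaved, and the lactone-bound C5 oxygen excludes glycol cleavage.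

Step 7
Reactants: 9 (1R,5R)-1-hydroxy-6-oxabicyclo[3.2.1]oct-2-ene-4,7-dione
Product: 10 (1R,4S,5R)-1,4-dihydroxy-6-oxabicyclo[3.2.1]oct-2-en-7-one
Conditions: NaBH4, CeCl3·7H2O, MeOH, −78 °C
Reagents that add atoms: none
Why: Luche 1,2-reduction of the enone should deliver hydride from the convex face to give mainly the C4 alcohol syn to the lactone bridge; either epimer serves, because this centre is consumed in step 8.

Step 8
Reactants: 10 (1R,4S,5R)-1,4-dihydroxy-6-oxabicyclo[3.2.1]oct-2-en-7-one
Product: 13 (1S,5R)-1-hydroxy-6-oxabicyclo[3.2.1]oct-3-en-7-one, via N-allyl sulfonylhydrazide 11 (not isolated), via allylic diazene 12 (not isolated)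
Conditions: 2-nitrobenzenesulfonylhydrazide (NBSH), PPh3, DEAD, THF, −30 °C; then 23 °C
Reagents that add atoms: none
Why: Myers reductive 1,3-transposition: Mitsunobu displacement of the allylic alcohol by NBSH, loss of sulfinic acid to the monoalkyl diazene and retro-ene loss of N2 deliver hydrogen to C2 and move the alkene to C3=C4 regiospecifically, while the tertiary C1–OH is inert to Mitsunobu activation.

Step 9
Reactants: 13 (1S,5R)-1-hydroxy-6-oxabicyclo[3.2.1]oct-3-en-7-one
Product: 14 (−)-quinide, (1S,3R,4R,5R)-1,3,4-trihydroxy-6-oxabicyclo[3.2.1]octan-7-one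
Conditions: OsO4 (2 mol %), NMO, acetone/H2O, 0 → 25 °C
Reagents that add atoms: osmium tetroxide O=[Os](=O)(=O)=O; N-methylmorpholine N-oxide C[N+]1([O-])CCOCC1; water O
Why: Upjohn syn-dihydroxylation from the convex face, anti to the lactone bridge, should set C3 and C4 cis to each other and trans to the C5 oxygen, the facial preference on which the classical racemic quinide synthesis rests.

Step 10
Reactants: 14 (−)-quinide; 15 (E)-3,4-diacetoxycinnamic acid
Product: 17 3-O-(3,4-di-O-acetylcaffeoyl)quinide, via acid chloride 16 (not isolated)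
Conditions: 15, (COCl)2, DMF (cat.), CH2Cl2, 25 °C, evaporate; then 14 (1.0 equiv), pyridine/CH2Cl2, DMAP (cat.), −20 → 0 °C
Reagents that add atoms: none
Why: Acylation with one equivalent of acid chloride should take the equatorial C3–OH of the lactone-locked chair ahead of the axial C4–OH and the tertiary C1–OH, as in known 3-O-acylations of quinide.

Step 11
Reactants: 17 3-O-(3,4-di-O-acetylcaffeoyl)quinide; 18 (E)-4-acetoxycinnamic acid
Product: 20 3-O-(3,4-di-O-acetylcaffeoyl)-4-O-(4-O-acetyl-p-coumaroyl)quinide, via acid chloride 19 (not isolated)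
Conditions: 18, (COCl)2, DMF (cat.), CH2Cl2, 25 °C, evaporate; then 17, pyridine/CH2Cl2, DMAP (cat.), 0 → 25 °C (1.5 equiv chloride)
Reagents that add atoms: none
Why: DMAP-catalysed acylation of the remaining secondary (axial) C4–OH should outpace that of the hindered tertiary C1–OH, as in the preparation of 3,4-diacylquinides.

Step 12
Reactants: 20 3-O-(3,4-di-O-acetylcaffeoyl)-4-O-(4-O-acetyl-p-coumaroyl)quinide
Product: 21 3-O-caffeoyl-4-O-p-coumaroylquinic acid (target)
Conditions: 2 M aq. HCl/THF (1:4), 25 °C, several days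
Reagents that add atoms: water O
Why: Acid hydrolysis should cleave the three phenyl acetates and open the strained γ-lactone to the C5–OH and the C1 carboxyl while the two alkyl cinnamate esters survive, and the acidic medium avoids the base-promoted acyl migration typical of acylquinic acids.

**Compound list**

1 | mucic acid (galactaric acid, meso) | OC(=O)[C@H](O)[C@@H](O)[C@@H](O)[C@H](O)C(=O)O | starting material
2 | 3-acetoxy-2-oxo-2H-pyran-6-carboxylic acid | CC(=O)OC1=CC=C(C(=O)O)OC1=O | intermediate
3 | methyl 3-hydroxy-2-oxo-2H-pyran-6-carboxylate | COC(=O)C1=CC=C(O)C(=O)O1 | intermediate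
4 | methyl vinyl ketone | CC(=O)C=C | starting material
5 | methyl (1R,4S,5R)-5-acetyl-4-hydroxy-3-oxo-2-oxabicyclo[2.2.2]oct-7-ene-1-carboxylate | COC(=O)[C@@]12C[C@@H](C(C)=O)[C@@](O)(C=C1)C(=O)O2 | intermediate
6 | methyl (1R,4S,5R)-5-acetoxy-4-hydroxy-3-oxo-2-oxabicyclo[2.2.2]oct-7-ene-1-carboxylate | COC(=O)[C@@]12C[C@@H](OC(C)=O)[C@@](O)(C=C1)C(=O)O2 | intermediate
7 | (1R,4S,5R)-1,4,5-trihydroxycyclohex-2-ene-1,4-dicarboxylic acid | OC(=O)[C@]1(O)C=C[C@@](O)(C(=O)O)[C@H](O)C1 | intermediate
8 | (1R,4S,5R)-1,4-dihydroxy-7-oxo-6-oxabicyclo[3.2.1]oct-2-ene-4-carboxylic acid | O[C@]1(C=C[C@@](O)(C(=O)O)[C@H]2C1)C(=O)O2 | intermediate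
9 | (1R,5R)-1-hydroxy-6-oxabicyclo[3.2.1]oct-2-ene-4,7-dione | O[C@]1(C=CC(=O)[C@H]2C1)C(=O)O2 | intermediate
10 | (1R,4S,5R)-1,4-dihydroxy-6-oxabicyclo[3.2.1]oct-2-en-7-one | O[C@]1(C=C[C@H](O)[C@H]2C1)C(=O)O2 | intermediate
11 | N-[(1R,4R,5R)-1-hydroxy-7-oxo-6-oxabicyclo[3.2.1]oct-2-en-4-yl]-2-nitrobenzenesulfonohydrazide (alkylated on the sulfonylated nitrogen) | O[C@]1(C=C[C@@H](N(N)S(=O)(=O)c3ccccc3[N+](=O)[O-])[C@H]2C1)C(=O)O2 | intermediate
12 | (1R,4R,5R)-4-diazenyl-1-hydroxy-6-oxabicyclo[3.2.1]oct-2-en-7-one | O[C@]1(C=C[C@@H](N=N)[C@H]2C1)C(=O)O2 | intermediate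
13 | (1S,5R)-1-hydroxy-6-oxabicyclo[3.2.1]oct-3-en-7-one | O[C@]1(CC=C[C@H]2C1)C(=O)O2 | intermediate
14 | (−)-quinide, (1S,3R,4R,5R)-1,3,4-trihydroxy-6-oxabicyclo[3.2.1]octan-7-one | O[C@]1(C[C@@H](O)[C@@H](O)[C@H]2C1)C(=O)O2 | intermediate
15 | (E)-3,4-diacetoxycinnamic acid | CC(=O)Oc1ccc(/C=C/C(=O)O)cc1OC(C)=O | starting material
16 | (E)-3,4-diacetoxycinnamoyl chloride | CC(=O)Oc1ccc(/C=C/C(Cl)=O)cc1OC(C)=O | intermediate
17 | 3-O-(3,4-di-O-acetylcaffeoyl)quinide (configuration of 14) | O[C@]1(C[C@@H](OC(=O)/C=C/c3ccc(OC(C)=O)c(OC(C)=O)c3)[C@@H](O)[C@H]2C1)C(=O)O2 | intermediate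
18 | (E)-4-acetoxycinnamic acid | CC(=O)Oc1ccc(/C=C/C(=O)O)cc1 | starting material
19 | (E)-4-acetoxycinnamoyl chloride | CC(=O)Oc1ccc(/C=C/C(Cl)=O)cc1 | intermediate
20 | 3-O-(3,4-di-O-acetylcaffeoyl)-4-O-(4-O-acetyl-p-coumaroyl)quinide (configuration of 14) | O[C@]1(C[C@@H](OC(=O)/C=C/c3ccc(OC(C)=O)c(OC(C)=O)c3)[C@@H](OC(=O)/C=C/c4ccc(OC(C)=O)cc4)[C@H]2C1)C(=O)O2 | intermediate
21 | 3-O-caffeoyl-4-O-p-coumaroylquinic acid (C1–OH, C3–O and C4–O on one face; C5–OH and CO2H on the other) | O=C(/C=C/c1ccc(O)cc1)O[C@H]1[C@H](O)C[C@](O)(C(=O)O)C[C@H]1OC(=O)/C=C/c1ccc(O)c(O)c1 | target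

**Count and risks**

Total step count: 12. Longest linear sequence: 12 steps (1 → 21); acids 15 and 18 enter in steps 10 and 11.

Most likely to fail:

1. Step 3. The ester-stabilised pyronate may add sluggishly, and facial or endo/exo control by the catalyst may be insufficient. Fallback (auxiliary control with physical separation), from 2 back to 8: esterification of 2 with (1R,2S,5R)-menthol (DCC, cat. DMAP, CH2Cl2) should give (1R,2S,5R)-menthyl 3-acetoxy-2-oxo-2H-pyran-6-carboxylate F1. Mild acid methanolysis of the enol acetate (HCl, MeOH, 25 °C) should give (1R,2S,5R)-menthyl 3-hydroxy-2-oxo-2H-pyran-6-carboxylate F2. Achiral amine catalysis (Et3N, excess 4, CH2Cl2) should give the two endo adducts, which are diastereomers and are separated by crystallisation or chromatography: the (1R,4S,5R)-menthyl adduct F3 is kept and the (1S,4R,5S)-menthyl adduct F4 is removed. Baeyer–Villiger oxidation as in step 4 should give the menthyl 5-acetoxy adduct F5. The conditions of step 5, in which LiOH also cleaves the menthyl ester, return the route to 8.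

2. Step 4. The oxidant may attack the strained C7=C8 alkene, the Lewis acid may open the β-hydroxy ketone by retro-aldol reaction, or the electron-poor C5 may migrate too slowly. Fallback (take the alkene out of play, then use a conventional strong peracid), from 5 back to 6: bromine addition (Br2, CH2Cl2, 0 °C) should give the trans-7,8-dibromide of 5, F6, drawn as the isomer from bromide opening at C7 on the face away from the lactone bridge (either trans isomer serves). Oxidation with CF3CO3H (from (CF3CO)2O and urea–H2O2, Na2HPO4, CH2Cl2) should give the dibromo acetate F7. Zinc dust in AcOH restores the alkene and returns 6.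

3. Step 10. Discrimination between the equatorial C3–OH and axial C4–OH may be incomplete, with base-induced acyl migration or over-acylation at the tertiary OH. Fallback (temporary silyl differentiation and reversed order of acylation), from 14 back to 20: selective silylation of the equatorial hydroxyl (TBSCl, imidazole, DMF, 0 °C) should give 3-O-TBS-quinide F8. Acylation of the axial C4–OH with chloride 19 (pyridine, DMAP) should give 3-O-TBS-4-O-(4-O-acetyl-p-coumaroyl)quinide F9. Acidic desilylation (HF·pyridine, THF), which suppresses 4 → 3 acyl shift, should give 4-O-(4-O-acetyl-p-coumaroyl)quinide F10. Acylation of the freed C3–OH with chloride 16 (pyridine, DMAP) returns 20.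

**Further compounds**

F1 | step 3 | (1R,2S,5R)-menthyl 3-acetoxy-2-oxo-2H-pyran-6-carboxylate | C[C@@H]1CC[C@H]([C@@H](C1)OC(=O)C2=CC=C(OC(C)=O)C(=O)O2)C(C)C
F2 | step 3 | (1R,2S,5R)-menthyl 3-hydroxy-2-oxo-2H-pyran-6-carboxylate | C[C@@H]1CC[C@H]([C@@H](C1)OC(=O)C2=CC=C(O)C(=O)O2)C(C)C
F3 | step 3 | (1R,2S,5R)-menthyl (1R,4S,5R)-5-acetyl-4-hydroxy-3-oxo-2-oxabicyclo[2.2.2]oct-7-ene-1-carboxylate | C[C@@H]1CC[C@H]([C@@H](C1)OC(=O)[C@@]23C[C@@H](C(C)=O)[C@@](O)(C=C2)C(=O)O3)C(C)C
F4 | step 3 | (1R,2S,5R)-menthyl (1S,4R,5S)-5-acetyl-4-hydroxy-3-oxo-2-oxabicyclo[2.2.2]oct-7-ene-1-carboxylate (diastereomer removed) | C[C@@H]1CC[C@H]([C@@H](C1)OC(=O)[C@]23C[C@H](C(C)=O)[C@](O)(C=C2)C(=O)O3)C(C)C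
F5 | step 3 | (1R,2S,5R)-menthyl (1R,4S,5R)-5-acetoxy-4-hydroxy-3-oxo-2-oxabicyclo[2.2.2]oct-7-ene-1-carboxylate | C[C@@H]1CC[C@H]([C@@H](C1)OC(=O)[C@@]23C[C@@H](OC(C)=O)[C@@](O)(C=C2)C(=O)O3)C(C)C
F6 | step 4 | methyl 5-acetyl-7,8-dibromo-4-hydroxy-3-oxo-2-oxabicyclo[2.2.2]octane-1-carboxylate (trans-dibromide of 5) | COC(=O)[C@@]12C[C@@H](C(C)=O)[C@@](O)([C@H](Br)[C@H]1Br)C(=O)O2
F7 | step 4 | methyl 5-acetoxy-7,8-dibromo-4-hydroxy-3-oxo-2-oxabicyclo[2.2.2]octane-1-carboxylate (trans-dibromide of 6) | COC(=O)[C@@]12C[C@@H](OC(C)=O)[C@@](O)([C@H](Br)[C@H]1Br)C(=O)O2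
F8 | step 10 | 3-O-(tert-butyldimethylsilyl)quinide | O[C@]1(C[C@@H](O[Si](C)(C)C(C)(C)C)[C@@H](O)[C@H]2C1)C(=O)O2
F9 | step 10 | 3-O-(tert-butyldimethylsilyl)-4-O-(4-O-acetyl-p-coumaroyl)quinide | O[C@]1(C[C@@H](O[Si](C)(C)C(C)(C)C)[C@@H](OC(=O)/C=C/c3ccc(OC(C)=O)cc3)[C@H]2C1)C(=O)O2
F10 | step 10 | 4-O-(4-O-acetyl-p-coumaroyl)quinide | O[C@]1(C[C@@H](O)[C@@H](OC(=O)/C=C/c3ccc(OC(C)=O)cc3)[C@H]2C1)C(=O)O2
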